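Everything rests on cutting the C3–C4 bond of ring C. The feature used is that C3 sits next to the oxygen-bearing stereocentre C2 and C4 is a ketone carbon on ring A. C3 can therefore be the CH of a vinyl group on C2 and C4 the oxygenated carbon of a silyl enol ether, two 1-alkenes held close by O1 and the C4a–C8a edge of ring A. One ring-closing metathesis joins them, expels ethylene and gives ring C as a 4-silyloxy-2H-chromene under neutral conditions, with C2 untouched. The precursor is the (S)-1-arylallyl ether of the prenylated, 4-O-silylated resacetophenone, as its tert-butyldimethylsilyl enol ether.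

Key step: step 11

Assumption: the facial sense of the iridium step is assigned by analogy with cinnamyl carbonates and phenoxides, where the (Ra,Rc,Rc) phosphoramidite is taken to give (R)-1-arylallyl aryl ethers. The (Sa,Sc,Sc) ligand is therefore specified; its antipode would be used if the sense proved reversed.

Design remarks: C2 is S in 17, 19, 20 and 22 (priorities O > ring B aryl > vinyl or C3 > H). The 7-oxygen is carried as a triisopropylsilyl ether so that one buffered fluoride step removes both silyl groups and no acid meets the prenyl groups. The enol ether is made with base, not with a silyl triflate, so that no Lewis acid meets the benzylic allylic aryl ether.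

Step 1
Reactants: 1 2,4-dihydroxyacetophenone; 2 prenyl bromide (1-bromo-3-methylbut-2-ene)
Product: 3 1-[2,4-dihydroxy-3-(3-methylbut-2-en-1-yl)phenyl]ethan-1-one
Conditions: KOH (10% aq.), 0 °C → rt; chromatography
Reagents that add atoms: none
Why: C-alkylation of the resorcinolate in water (phenoxide C-prenylation) should go mainly to C3, the ring carbon flanked by both oxygens, and the 5-prenyl and O-prenyl isomers are removed by chromatography.

Step 2
Reactants: 3 1-[2,4-dihydroxy-3-(3-methylbut-2-en-1-yl)phenyl]ethan-1-one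
Product: 4 1-[2-hydroxy-3-(3-methylbut-2-en-1-yl)-4-(triisopropylsilyloxy)phenyl]ethan-1-one
Conditions: TIPSCl, imidazole, DMF, 0 °C → rt
Reagents that add atoms: triisopropylsilyl chloride (TIPSCl), CC(C)[Si](Cl)(C(C)C)C(C)C
Why: Phenol silylation should take only the 4-hydroxyl, because the 2-hydroxyl is locked in a hydrogen bond to the acetyl group and is far less nucleophilic.

Step 3
Reactants: 5 3-bromo-4-hydroxybenzaldehyde; 6 3-chloro-3-methylbut-1-yne
Product: 7 3-bromo-4-[(2-methylbut-3-yn-2-yl)oxy]benzaldehyde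
Conditions: CuCl2 (cat.), DBU, MeCN, 0 °C
Reagents that add atoms: none
Why: Copper-catalysed propargylic etherification of a phenol with a tertiary propargyl chloride, which works best with acidic phenols such as this 4-formylphenol.

Step 4
Reactants: 7 3-bromo-4-[(2-methylbut-3-yn-2-yl)oxy]benzaldehyde
Product: 9 8-bromo-2,2-dimethyl-2H-chromene-6-carbaldehyde, via allenyl phenol 8 (not isolated)
Conditions: N,N-diethylaniline, 190 °C
Reagents that add atoms: none
Why: Aromatic propargyl Claisen rearrangement to the only free ortho carbon gives allenyl phenol 8, which closes to the 2,2-dimethyl-2H-chromene by a 1,5-hydrogen shift and 6π oxa-electrocyclisation.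

Step 5
Reactants: 9 8-bromo-2,2-dimethyl-2H-chromene-6-carbaldehyde; 10 tributyl(3-methylbut-2-en-1-yl)stannane
Product: 11 2,2-dimethyl-8-(3-methylbut-2-en-1-yl)-2H-chromene-6-carbaldehyde
Conditions: Pd(PPh3)4 (5 mol%), DMF, 90 °C
Reagents that add atoms: none
Why: Stille coupling, in which the aryl bromide adds to zerovalent palladium, the allyl group is transferred from tin and reductive elimination at the less substituted allyl terminus gives the linear prenyl arene, with the aldehyde tolerated.

Step 6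
Reactants: 11 2,2-dimethyl-8-(3-methylbut-2-en-1-yl)-2H-chromene-6-carbaldehyde; 12 ethyl (triphenylphosphoranylidene)acetate
Product: 13 ethyl (E)-3-[2,2-dimethyl-8-(3-methylbut-2-en-1-yl)-2H-chromen-6-yl]prop-2-enoate
Conditions: toluene, 80 °C
Reagents that add atoms: none
Why: Wittig olefination of an aromatic aldehyde with a stabilised ylide, which should give the (E)-enoate and needs no added base.

Step 7
Reactants: 13 ethyl (E)-3-[2,2-dimethyl-8-(3-methylbut-2-en-1-yl)-2H-chromen-6-yl]prop-2-enoate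
Product: 14 (E)-3-[2,2-dimethyl-8-(3-methylbut-2-en-1-yl)-2H-chromen-6-yl]prop-2-en-1-ol
Conditions: i-Bu2AlH (2.2 equiv), CH2Cl2, −78 °C; aq. potassium sodium tartrate (KNaC4H4O6)
Reagents that add atoms: none
Why: 1,2-Reduction of the unsaturated ester by the aluminium hydride at low temperature gives the (E)-allylic alcohol and leaves the prenyl and chromene olefins alone.

Step 8
Reactants: 14 (E)-3-[2,2-dimethyl-8-(3-methylbut-2-en-1-yl)-2H-chromen-6-yl]prop-2-en-1-ol
Product: 15 (E)-3-[2,2-dimethyl-8-(3-methylbut-2-en-1-yl)-2H-chromen-6-yl]prop-2-en-1-yl methyl carbonate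
Conditions: ClCO2Me, pyridine, CH2Cl2, 0 °C
Reagents that add atoms: methyl chloroformate, COC(=O)Cl
Why: Acylation of the primary alcohol with a chloroformate gives the allylic carbonate, the leaving group needed for the iridium allyl chemistry of step 9.

Step 9
Reactants: 4 1-[2-hydroxy-3-(3-methylbut-2-en-1-yl)-4-(triisopropylsilyloxy)phenyl]ethan-1-one; 15 (E)-3-[2,2-dimethyl-8-(3-methylbut-2-en-1-yl)-2H-chromen-6-yl]prop-2-en-1-yl methyl carbonate
Product: 17 1-[2-{[(1S)-1-(2,2-dimethyl-8-prenyl-2H-chromen-6-yl)prop-2-en-1-yl]oxy}-3-prenyl-4-(triisopropylsilyloxy)phenyl]ethan-1-one, via sodium phenoxide 16 (not isolated)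
Conditions: 4, NaH, THF, 0 °C; then 15, [Ir(cod)Cl]2 (2 mol%), L* (4 mol%, pre-activated with n-PrNH2), THF, 50 °C; L* = (Sa,Sc,Sc)-O,O'-(1,1'-binaphthyl-2,2'-diyl) N,N-bis(1-phenylethyl)phosphoramidite
Reagents that add atoms: none
Why: Iridium-catalysed asymmetric allylic etherification, in which the cyclometalated iridium phosphoramidite complex ionises the carbonate to an allyl complex, the phenoxide attacks its aryl-substituted terminus to give the branched ether, and the (Sa,Sc,Sc) ligand selects the face that gives the (S) configuration at the future C2.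

Step 10
Reactants: 17 1-[2-{[(1S)-1-(2,2-dimethyl-8-prenyl-2H-chromen-6-yl)prop-2-en-1-yl]oxy}-3-prenyl-4-(triisopropylsilyloxy)phenyl]ethan-1-one
Product: 19 tert-butyldimethylsilyl enol ether of 17 (1-silyloxyvinyl arene), via potassium enolate 18 (not isolated)
Conditions: KN(SiMe3)2, THF, −78 °C; then TBSCl, −78 → 0 °C; pH 7 work-up, Et3N-washed silica
Reagents that add atoms: tert-butyldimethylsilyl chloride (TBSCl), CC(C)(C)[Si](C)(C)Cl
Why: Kinetic deprotonation of the methyl ketone, its only enolisable position, followed by O-silylation of the potassium enolate gives the 2-silyloxy-1-alkene without any Lewis acid that could ionise the benzylic allylic aryl ether.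

Step 11
Reactants: 19 tert-butyldimethylsilyl enol ether of 17
Product: 20 (2S)-4-(tert-butyldimethylsilyloxy)-2-(2,2-dimethyl-8-prenyl-2H-chromen-6-yl)-8-prenyl-7-(triisopropylsilyloxy)-2H-chromene
Conditions: second-generation Grubbs catalyst RuCl2(=CHPh)(PCy3)(H2IMes) (5–10 mol%), 1,4-benzoquinone (10 mol%), degassed toluene (0.005 M), 60 °C, Ar sparge; filtration through Et3N-washed silica
Reagents that add atoms: none
Why: The catalyst loads at the monosubstituted vinyl group on C2, the new ruthenium alkylidene at C3 adds across the CH2 terminus of the silyl enol ether, and the ruthenacyclobutane breaks down to the C3=C4 bond and RuCl2(=CH2)(H2IMes), which carries the chain with loss of ethylene. The closest known reaction type is ring-closing metathesis of acyclic silyl enol ethers that carry a terminal alkene, which gives cyclic silyl enol ethers with this catalyst. Ring C closes as a six-membered ring by intramolecular cycloaddition and cycloreversion between two alkene carbons already held 1,6 to each other through O1 and the C4a–C8a arene bond, and the closure is irreversible once ethylene is swept out. No stereocentre is formed, and C2 keeps its configuration because the medium is neutral and C4 is not yet a carbonyl that could open the ring to a chalcone. The step needs closure on the enol ether and not on the 8-prenyl olefin (seven-membered benzoxepine, loss of isobutene): the enol ether offers a bare CH2 terminus and the smaller ring, whereas the prenyl olefin is trisubstituted, would have to place ruthenium on its CMe2 carbon and is flanked by the bulky triisopropylsilyl ether. Benzoquinone removes ruthenium hydride so the allylic ether double bond does not migrate towards C2, and high dilution suppresses cross-metathesis with the prenyl groups.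

Step 12
Reactants: 20 (2S)-4-(tert-butyldimethylsilyloxy)-2-(2,2-dimethyl-8-prenyl-2H-chromen-6-yl)-8-prenyl-7-(triisopropylsilyloxy)-2H-chromene
Product: 22 (2S)-7-hydroxy-2-[2,2-dimethyl-8-(3-methylbut-2-en-1-yl)-2H-chromen-6-yl]-8-(3-methylbut-2-en-1-yl)chroman-4-one (target), via 7-O-triisopropylsilyl flavanone 21 (not isolated)
Conditions: Bu4NF (3 equiv), AcOH (3 equiv), THF, 0 °C → rt
Reagents that add atoms: none
Why: Fluoride-mediated desilylation, in which the enol freed from the silyl enol ether is protonated at C3 by acetic acid to give the C4 ketone and the aryl silyl ether is cleaved in the same pot, while the buffer prevents enolate build-up and retro-oxa-Michael ring opening so that C2 stays S.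

Compound list
1 | 2,4-dihydroxyacetophenone | CC(=O)c1ccc(O)cc1O | starting material
2 | prenyl bromide (1-bromo-3-methylbut-2-ene) | CC(C)=CCBr | starting material
3 | 1-[2,4-dihydroxy-3-(3-methylbut-2-en-1-yl)phenyl]ethan-1-one | CC(=O)c1ccc(O)c(CC=C(C)C)c1O | intermediate
4 | 1-[2-hydroxy-3-(3-methylbut-2-en-1-yl)-4-(triisopropylsilyloxy)phenyl]ethan-1-one | CC(=O)c1ccc(O[Si](C(C)C)(C(C)C)C(C)C)c(CC=C(C)C)c1O | intermediate
5 | 3-bromo-4-hydroxybenzaldehyde | O=Cc1ccc(O)c(Br)c1 | starting material
6 | 3-chloro-3-methylbut-1-yne | CC(C)(Cl)C#C | starting material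
7 | 3-bromo-4-[(2-methylbut-3-yn-2-yl)oxy]benzaldehyde | O=Cc1ccc(OC(C)(C)C#C)c(Br)c1 | intermediate
8 | 3-bromo-4-hydroxy-5-(3-methylbuta-1,2-dien-1-yl)benzaldehyde (allenyl phenol, formed in the flask) | O=Cc1cc(Br)c(O)c(C=C=C(C)C)c1 | intermediate
9 | 8-bromo-2,2-dimethyl-2H-chromene-6-carbaldehyde | CC1(C)C=Cc2cc(C=O)cc(Br)c2O1 | intermediate
10 | tributyl(3-methylbut-2-en-1-yl)stannane | CCCC[Sn](CCCC)(CCCC)CC=C(C)C | starting material
11 | 2,2-dimethyl-8-(3-methylbut-2-en-1-yl)-2H-chromene-6-carbaldehyde | CC(C)=CCc1cc(C=O)cc2c1OC(C)(C)C=C2 | intermediate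
12 | ethyl (triphenylphosphoranylidene)acetate | CCOC(=O)C=P(c1ccccc1)(c1ccccc1)c1ccccc1 | starting material
13 | ethyl (E)-3-[2,2-dimethyl-8-(3-methylbut-2-en-1-yl)-2H-chromen-6-yl]prop-2-enoate | CC(C)=CCc1cc(/C=C/C(=O)OCC)cc2c1OC(C)(C)C=C2 | intermediate
14 | (E)-3-[2,2-dimethyl-8-(3-methylbut-2-en-1-yl)-2H-chromen-6-yl]prop-2-en-1-ol | CC(C)=CCc1cc(/C=C/CO)cc2c1OC(C)(C)C=C2 | intermediate
15 | (E)-3-[2,2-dimethyl-8-(3-methylbut-2-en-1-yl)-2H-chromen-6-yl]prop-2-en-1-yl methyl carbonate | CC(C)=CCc1cc(/C=C/COC(=O)OC)cc2c1OC(C)(C)C=C2 | intermediate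
16 | sodium 2-acetyl-6-(3-methylbut-2-en-1-yl)-5-(triisopropylsilyloxy)phenolate (formed in the flask) | CC(=O)c1ccc(O[Si](C(C)C)(C(C)C)C(C)C)c(CC=C(C)C)c1[O-].[Na+] | intermediate
17 | 1-[2-{[(1S)-1-(2,2-dimethyl-8-prenyl-2H-chromen-6-yl)prop-2-en-1-yl]oxy}-3-prenyl-4-(triisopropylsilyloxy)phenyl]ethan-1-one | CC(C)=CCc1cc([C@@H](Oc3c(C(C)=O)ccc(O[Si](C(C)C)(C(C)C)C(C)C)c3CC=C(C)C)C=C)cc2c1OC(C)(C)C=C2 | intermediate
18 | potassium enolate of 17 (formed in the flask) | CC(C)=CCc1cc([C@@H](Oc3c(C(=C)[O-])ccc(O[Si](C(C)C)(C(C)C)C(C)C)c3CC=C(C)C)C=C)cc2c1OC(C)(C)C=C2.[K+] | intermediate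
19 | tert-butyldimethylsilyl enol ether of 17, (S) at the allylic ether carbon (metathesis precursor) | CC(C)=CCc1cc([C@@H](Oc3c(C(=C)O[Si](C)(C)C(C)(C)C)ccc(O[Si](C(C)C)(C(C)C)C(C)C)c3CC=C(C)C)C=C)cc2c1OC(C)(C)C=C2 | intermediate
20 | (2S)-4-(tert-butyldimethylsilyloxy)-2-(2,2-dimethyl-8-prenyl-2H-chromen-6-yl)-8-prenyl-7-(triisopropylsilyloxy)-2H-chromene | CC(C)=CCc1cc([C@@H]2C=C(O[Si](C)(C)C(C)(C)C)c3ccc(O[Si](C(C)C)(C(C)C)C(C)C)c(CC=C(C)C)c3O2)cc2c1OC(C)(C)C=C2 | intermediate
21 | (2S)-2-(2,2-dimethyl-8-prenyl-2H-chromen-6-yl)-8-prenyl-7-(triisopropylsilyloxy)chroman-4-one (formed in the flask) | CC(C)=CCc1cc([C@@H]2CC(=O)c3ccc(O[Si](C(C)C)(C(C)C)C(C)C)c(CC=C(C)C)c3O2)cc2c1OC(C)(C)C=C2 | intermediate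
22 | (2S)-7-hydroxy-2-[2,2-dimethyl-8-(3-methylbut-2-en-1-yl)-2H-chromen-6-yl]-8-(3-methylbut-2-en-1-yl)chroman-4-one | CC(C)=CCc1cc([C@@H]2CC(=O)c3ccc(O)c(CC=C(C)C)c3O2)cc2c1OC(C)(C)C=C2 | target

Total step count: 12 (ring A, steps 1–2; ring B, steps 3–8; union and endgame, steps 9–12).
Longest linear sequence: 10 steps (steps 3–12, from 3-bromo-4-hydroxybenzaldehyde).

Steps most likely to fail

1. Step 11. The alkylidene at C3 may close on the 8-prenyl olefin of ring A (seven-membered ring, loss of isobutene) or cross-metathesise with a prenyl group instead of closing on the enol ether. Ruthenium hydride may also move the allylic ether double bond and destroy C2. Fallback, from 1 back to 22: the ring A prenyl group is installed only after ring closure, so no competing olefin sits on ring A during metathesis.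
 - Iodination of 1 at C3 (iodine I2, HIO3, aqueous EtOH) should give 1-(2,4-dihydroxy-3-iodophenyl)ethan-1-one F1.
 - TIPSCl and imidazole give the 4-O-triisopropylsilyl ether F2, and NaH gives its sodium phenoxide F3.
 - F3 is etherified with 15 under the iridium conditions of step 9 to the (S)-allyl ether ketone F4.
 - KN(SiMe3)2 gives potassium enolate F5, and TBSCl gives the tert-butyldimethylsilyl enol ether F6.
 - Ring-closing metathesis with RuCl2(=CHPh)(PCy3)(H2IMes) gives the 8-iodo-4-silyloxy-2H-chromene F7.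
 - Bu4NF with AcOH gives, through the 7-O-triisopropylsilyl 8-iodoflavanone F8, the (2S)-7-hydroxy-8-iodoflavanone F9.
 - Stille coupling of F9 with 10 (Pd(PPh3)4, DMF, 80 °C, neutral) gives 22.

2. Step 9. The hindered, chelated phenoxide may attack the iridium allyl complex slowly, so that the branched ether re-ionises and drifts to the linear isomer with erosion of enantiopurity. Fallback, from 11 back to 17: the C2–O bond is made by SN2 displacement instead of through a metal allyl complex.
 - CH2=CHMgBr adds to 11 (THF, −78 °C) to give racemic 1-(2,2-dimethyl-8-prenyl-2H-chromen-6-yl)prop-2-en-1-ol F10.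
 - Candida antarctica lipase B with vinyl acetate should acylate the (R) enantiomer (aryl as the large group, vinyl as the medium group) to the (R)-acetate F11, which is separated from unreacted (S)-alcohol.
 - K2CO3 in MeOH gives the (R)-alcohol F12.
 - Mitsunobu reaction of F12 with phenol 4 (PPh3, DIAD, toluene, −20 °C) displaces the activated hydroxyl with inversion and gives 17.

3. Step 1. Alkylation may spread over C3, C5 and the oxygens and may go on to dialkylation, leaving little 3. Fallback, from 1 and 6 back to 3: the prenyl group is delivered to C3 by a sigmatropic shift.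
 - Copper-catalysed etherification of the free 4-hydroxyl of 1 with 6 (CuCl2 cat., DBU, MeCN) gives 1-[2-hydroxy-4-(2-methylbut-3-yn-2-yloxy)phenyl]ethan-1-one F13.
 - Semi-hydrogenation (H2, Pd on CaCO3 poisoned with Pb(OAc)2, quinoline) gives the 1,1-dimethylallyl ether F14.
 - Aromatic Claisen rearrangement (N,N-diethylaniline, 150 °C) transfers the allyl unit with allylic inversion, as a prenyl group, to C3 and gives 3. C3 is favoured over C5 by the bond fixation of the chelated 2-hydroxyacetophenone.

Further compounds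
F1 | step 11 | 1-(2,4-dihydroxy-3-iodophenyl)ethan-1-one | CC(=O)c1ccc(O)c(I)c1O
F2 | step 11 | 1-[2-hydroxy-3-iodo-4-(triisopropylsilyloxy)phenyl]ethan-1-one | CC(=O)c1ccc(O[Si](C(C)C)(C(C)C)C(C)C)c(I)c1O
F3 | step 11 | sodium 2-acetyl-6-iodo-5-(triisopropylsilyloxy)phenolate | CC(=O)c1ccc(O[Si](C(C)C)(C(C)C)C(C)C)c(I)c1[O-].[Na+]
F4 | step 11 | 1-[2-{[(1S)-1-(2,2-dimethyl-8-prenyl-2H-chromen-6-yl)prop-2-en-1-yl]oxy}-3-iodo-4-(triisopropylsilyloxy)phenyl]ethan-1-one | CC(C)=CCc1cc([C@@H](Oc3c(C(C)=O)ccc(O[Si](C(C)C)(C(C)C)C(C)C)c3I)C=C)cc2c1OC(C)(C)C=C2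
F5 | step 11 | potassium enolate of F4 | CC(C)=CCc1cc([C@@H](Oc3c(C(=C)[O-])ccc(O[Si](C(C)C)(C(C)C)C(C)C)c3I)C=C)cc2c1OC(C)(C)C=C2.[K+]
F6 | step 11 | tert-butyldimethylsilyl enol ether of F4 | CC(C)=CCc1cc([C@@H](Oc3c(C(=C)O[Si](C)(C)C(C)(C)C)ccc(O[Si](C(C)C)(C(C)C)C(C)C)c3I)C=C)cc2c1OC(C)(C)C=C2
F7 | step 11 | (2S)-4-(tert-butyldimethylsilyloxy)-2-(2,2-dimethyl-8-prenyl-2H-chromen-6-yl)-8-iodo-7-(triisopropylsilyloxy)-2H-chromene | CC(C)=CCc1cc([C@@H]2C=C(O[Si](C)(C)C(C)(C)C)c3ccc(O[Si](C(C)C)(C(C)C)C(C)C)c(I)c3O2)cc2c1OC(C)(C)C=C2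
F8 | step 11 | (2S)-2-(2,2-dimethyl-8-prenyl-2H-chromen-6-yl)-8-iodo-7-(triisopropylsilyloxy)chroman-4-one | CC(C)=CCc1cc([C@@H]2CC(=O)c3ccc(O[Si](C(C)C)(C(C)C)C(C)C)c(I)c3O2)cc2c1OC(C)(C)C=C2
F9 | step 11 | (2S)-7-hydroxy-8-iodo-2-(2,2-dimethyl-8-prenyl-2H-chromen-6-yl)chroman-4-one | CC(C)=CCc1cc([C@@H]2CC(=O)c3ccc(O)c(I)c3O2)cc2c1OC(C)(C)C=C2
F10 | step 9 | racemic 1-(2,2-dimethyl-8-prenyl-2H-chromen-6-yl)prop-2-en-1-ol | CC(C)=CCc1cc(C(O)C=C)cc2c1OC(C)(C)C=C2
F11 | step 9 | (1R)-1-(2,2-dimethyl-8-prenyl-2H-chromen-6-yl)prop-2-en-1-yl acetate | CC(C)=CCc1cc([C@H](OC(C)=O)C=C)cc2c1OC(C)(C)C=C2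
F12 | step 9 | (1R)-1-(2,2-dimethyl-8-prenyl-2H-chromen-6-yl)prop-2-en-1-ol | CC(C)=CCc1cc([C@H](O)C=C)cc2c1OC(C)(C)C=C2
F13 | step 1 | 1-[2-hydroxy-4-(2-methylbut-3-yn-2-yloxy)phenyl]ethan-1-one | CC(=O)c1ccc(OC(C)(C)C#C)cc1O
F14 | step 1 | 1-[2-hydroxy-4-(2-methylbut-3-en-2-yloxy)phenyl]ethan-1-one | CC(=O)c1ccc(OC(C)(C)C=C)cc1O
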